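(All runs were computed from invented constants; noise was put on by code.)

Ask first which given number can move the share of E turned into Q in the Tuesday's run at 33 min, and test each in powers of ten. E goes to Q under the catalyst Z.

| flask | E | Z | time |
|---|---|---|---|
| Friday's | 0.100 M | 2.00 × 10⁻⁴ M |  |
| Wednesday's | 0.0400 M | 2.00 × 10⁻⁴ M |  |
| Sunday's | 0.150 M | 2.00 × 10⁻⁴ M |  |
| Thursday's | 0.100 M | 4.00 × 10⁻⁴ M |  |
| Tuesday's | 0.0330 M | 2.00 × 10⁻⁴ M | 33 min |

- Friday's run (time / min: [Q] / M): 6.6: 0.0133; 13: 0.0253; 20: 0.0386; 26: 0.0486; 33: 0.0603
- Wednesday's run (time / min: [Q] / M): 6.6: 0.0061; 13: 0.0122; 20: 0.0170; 26: 0.0204; 33: 0.0238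
- Sunday's run (time / min: [Q] / M): 6.6: 0.0148; 13: 0.0308; 20: 0.0500; 26: 0.0654; 33: 0.0829
- Thursday's run (time / min: [Q] / M): 6.6: 0.0236; 13: 0.0457; 20: 0.0638; 26: 0.0751; 33: 0.0857

(each reading ± 5 × 10⁻⁴ M)

- Overall: E -> Q, with Z as catalyst.
- Constant volume, constant temperature.
- What is held in complexes is read along with the free species.
- An order is taken over about fifteen percent of the charge, up and down.

1. the exponent of [E] in the starting rate at the charge of the Friday's run (at the point where two percent of the E have become Q) (one fixed amount of Q, the same in the runs compared)
2. the exponent of [Z] in the starting rate at the charge of the Friday's run (at the point where two percent of the E have become Q)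
3. the Wednesday's run starts with 0.0600 M less of E than the Friday's run, and with no Q. Compared where both hold the same amount of E, once fifteen percent of what the Wednesday's run was charged with has turned into Q, is the Wednesday's run faster, slower or alike (within a tenth)?
4. Q in the Tuesday's run at 33 min, as a share of the E charged

I start with the charge of E. From the Wednesday's run to the Friday's run it rises by 0.398 of a decade, and the share turned at the last reading goes from 59.5% to 60.3%, a step of 0.8 percentage points. The Tuesday's charge lies 0.0835 of a decade below the Wednesday's, so in proportion I take off 0.17 points.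

Next comes Z. The Thursday's run holds twice the Z of the Friday's run, which is 0.301 of a decade, and its last share stands 25 points higher than the Friday's. This step is larger than the step from the charge of E, but the Tuesday's Z equals the Wednesday's. I need no correction for time, since 33 min is the time of the Wednesday's last reading.

So that last reading must be known well. Its scatter is 1.25% of the charge, more than my charge correction.

Now the number. I carry the decade time, the minutes in which the fraction of the charge still unturned falls by a factor of 10 at a steady pace on the logarithmic scale. The Wednesday's run gives 84.1 min. Over 33 min that leaves the Tuesday's run a turned share of 59.5%, and my correction makes it 59.3%.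

The forecast gives 58%, within 53% to 62%, which is below mine. Its ground is the same run: “Wednesday looks first-order”. It puts the order in E at 0.45 (0.2 to 0.75) and in Z at 0.85 (0.7 to 1), and its word for the Wednesday's run against the Friday's at equal E is slower.

    Z + E ⇌ ZE, settled at all times (6.470 L mol⁻¹)
    ZE + E ⇌ ZE2, settled at all times (183.0 L mol⁻¹)
    ZE2 → Q + ZE (17.52 min⁻¹)
    2 E ⇌ E2, settled at all times (25.90 L mol⁻¹)
    E + Q → 2 Q (0.3930 L mol⁻¹ min⁻¹)

The Tuesday's run gives 59.4%. The orders come to 0.52 in E and 0.98 in Z, and the word for the Wednesday's run against the Friday's at equal E is slower. The Thursday's rate over the Friday's, where the same amount of Q has been made, is 2.0. In the Tuesday's run, the decade time leaves 40.5% of the charge unturned, and the flask leaves 40.6%. Read as a half-life, the decade time from the Wednesday's run gives 25.3 min, and the Sunday's run reaches half of its charge at 29.8 min.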